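**Retrosynthetic overview**

1. Feature (atoms numbered by their position in the target SMILES): the nine-membered ring E (N10, C11, C12, C22, C28, C29, C30, C32, C34) carries the lactam carbonyl C8 and the ketone C30 at the two ends of what is a single C8=C30 bond in a tertiary enamine. There it is the fusion bond of cyclohexene F (C7, C8, C30, C29, C28, C22) and pyrroline G (N10, C8, C30, C32, C34); cutting it with singlet oxygen gives ring E without any medium-ring closure.
2. Piperidine D (C7, C8, N10, C11, C12, C22) and ring F form a 2-azabicyclo[3.3.1]nonane with C8 at a bridgehead, so the enamine is a bridgehead alkene and cannot be made by equilibrium condensation. It is released by syn-elimination from the C8 carbinolamine, which is assembled from a C11 amine, the C8 ketone and a C34 aldehyde (rings D and G together).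
3. Hydroxy-enone ring B (C14, C15, C16, C18, C19, C20) comes from a para-alkylphenol by oxidative dearomatization and conjugate reduction. Cyclopentane A (C5, C6, C7, C15, C16) and cyclohexene C (C7, C15, C14, C13, C12, C22) come from two palladium enolate arylations on one bromo-chloro-arene (ketone at C7 with C–Br, then ester at C5 with C–Cl).
4. C22 and C12 come from an Ireland–Claisen rearrangement of a cyclohexenyl 3-arylpropanoate whose C8 carbinol is set by a CBS reduction; ring F comes from cyclohexane-1,3-dione and methyl acrylate; C32 comes from an iridium-catalysed branched allylation at C30.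
5. Order of rings: F, then C, then A, then oxidation of B, then D together with G, then E.

Key step: step 28

Remark: C30 (until step 26), C7 (in 20–23, 26, 27) and C8 (in 20–22) are epimerizable or are destroyed later and are written without configuration; Ar in names means 6-(benzyloxy)-2-bromo-3-chlorophenyl.

**Route**

Step 1
Reactants: 1 cyclohexane-1,3-dione; 2 methyl acrylate
Product: 3 methyl 3-(2,6-dioxocyclohexyl)propanoate
Conditions: NaOMe (0.1 equiv), MeOH, 60 °C
Reagents that add atoms: none
Why: Michael addition of the dione C2 carbon (future C7) to the acrylate installs C6, C5 and the ester carbon in one operation.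

Step 2
Reactants: 3 methyl 3-(2,6-dioxocyclohexyl)propanoate
Product: 4 methyl 3-(2-iodo-6-oxocyclohex-1-en-1-yl)propanoate
Conditions: PPh3, I2, Et3N, MeCN, reflux
Reagents that add atoms: iodine, II
Why: The enol oxygen of the vinylogous acid is activated as an oxyphosphonium ion and replaced by iodide through addition–elimination, giving the β-iodo enone (C22–I, C8 ketone).

Step 3
Reactants: 4 methyl 3-(2-iodo-6-oxocyclohex-1-en-1-yl)propanoate; 5 potassium [(benzyloxy)methyl]trifluoroborate
Product: 6 methyl 3-{2-[(benzyloxy)methyl]-6-oxocyclohex-1-en-1-yl}propanoate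
Conditions: Pd(OAc)2 (5 mol %), RuPhos, Cs2CO3, dioxane/H2O (10:1), 80 °C
Reagents that add atoms: none
Why: Suzuki–Miyaura coupling of an alkoxymethyl trifluoroborate with the activated β-iodo enone puts the C23 benzyloxymethyl group on C22.

Step 4
Reactants: 6 methyl 3-{2-[(benzyloxy)methyl]-6-oxocyclohex-1-en-1-yl}propanoate
Product: 7 methyl 3-{(6S)-2-[(benzyloxy)methyl]-6-hydroxycyclohex-1-en-1-yl}propanoate
Conditions: (R)-2-methyl-CBS-oxazaborolidine (0.2 equiv), BH3·SMe2, THF, −30 °C; MeOH
Reagents that add atoms: none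
Why: Corey–Bakshi–Shibata reduction, in which the catalyst tells the substituted alkenyl side (large) from the ring CH2 (small), gives the S carbinol at C8 and leaves the ester alone.

Step 5
Reactants: 8 3-bromo-4-chlorophenol; 9 benzyl bromide
Product: 10 4-(benzyloxy)-2-bromo-1-chlorobenzene
Conditions: K2CO3, DMF, rt
Reagents that add atoms: none
Why: Williamson ether synthesis protects the future C20 oxygen as a benzyl ether that survives strong bases and palladium.

Step 6
Reactants: 10 4-(benzyloxy)-2-bromo-1-chlorobenzene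
Product: 12 6-(benzyloxy)-2-bromo-3-chlorobenzaldehyde, via aryllithium 11 (not isolated)
Conditions: LDA, THF, −78 °C; DMF; aq. NH4Cl
Reagents that add atoms: N,N-dimethylformamide, CN(C)C=O
Why: Directed ortho-lithiation removes the most acidic hydrogen, the one flanked by OBn and Br, and formylation places C13 on C14 with Br on C15 and Cl on C16.

Step 7
Reactants: 12 6-(benzyloxy)-2-bromo-3-chlorobenzaldehyde; 13 2,2-dimethyl-1,3-dioxane-4,6-dione (Meldrum's acid)
Product: 15 5-(Ar-methyl)-2,2-dimethyl-1,3-dioxane-4,6-dione, via arylidene Meldrum's acid 14 (not isolated)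
Conditions: diethyl 2,6-dimethyl-1,4-dihydropyridine-3,5-dicarboxylate (Hantzsch ester), L-proline (cat.), EtOH, rt
Reagents that add atoms: none
Why: Knoevenagel condensation followed in the same flask by conjugate hydride transfer from the dihydropyridine (reductive alkylation) saturates the new C=C without touching C–Br, C–Cl or the benzyl ether.

Step 8
Reactants: 15 5-(Ar-methyl)-2,2-dimethyl-1,3-dioxane-4,6-dione
Product: 16 3-Ar-propanoic acid
Conditions: pyridine/H2O (10:1), 100 °C
Reagents that add atoms: water, O
Why: Hydrolysis of the acylal and decarboxylation of the malonic acid leave the C11 acid with C12 and C13 in place.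

Step 9
Reactants: 7 methyl 3-{(6S)-2-[(benzyloxy)methyl]-6-hydroxycyclohex-1-en-1-yl}propanoate; 16 3-Ar-propanoic acid
Product: 17 C8 ester of 7 with acid 16
Conditions: EDC·HCl, DMAP, CH2Cl2, 0 °C to rt
Reagents that add atoms: none
Why: Carbodiimide (Steglich) esterification joins the two fragments through the allylic C8 oxygen without touching the C8 stereocentre.

Step 10
Reactants: 17 C8 ester of 7 with acid 16
Product: 19 ring-F cyclohex-2-ene (C7=C8) bearing CH2CH2CO2Me on C7 and, on quaternary C22, CH2OBn and CH(CO2H)CH2Ar, via bis(silyl ketene acetal) 18 (not isolated)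
Conditions: LDA (2.3 equiv), THF/DMPU (4:1), −78 °C; TBSCl; then 65 °C; 1 M HCl
Reagents that add atoms: none
Why: Ireland–Claisen rearrangement, in which the ketene acetal with C13 cis to OSi reacts through the boat-like transition state usual for cyclohexenyl esters, forms C12–C22 on the ring face that carried the C8 oxygen (so C22 follows from the CBS-set carbinol) with the C13 chain pointing away from the ring (which sets C12), while the ketene acetal of the methyl ester simply reverts on work-up.

Step 11
Reactants: 19 Claisen acid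
Product: 21 diol (C11–OH and C8–OH), via organoborane 20 (not isolated)
Conditions: BH3·THF (4 equiv), THF, 0 °C to rt; then 30% H2O2, aq. NaHCO3, 0 °C
Reagents that add atoms: hydrogen peroxide, OO
Why: Borane reduces the carboxylic acid much faster than the ester and hydroborates the trisubstituted C7=C8 bond with boron on the less substituted C8, so oxidation gives the C8 alcohol that becomes the ketone.

Step 12
Reactants: 21 diol
Product: 22 C11 O-tert-butyldiphenylsilyl ether
Conditions: TBDPSCl, imidazole, CH2Cl2, 0 °C
Reagents that add atoms: tert-butyl(chloro)diphenylsilane, CC(C)(C)[Si](Cl)(c1ccccc1)c1ccccc1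
Why: Silylation is selective for the primary C11 hydroxyl over the hindered secondary C8 hydroxyl.

Step 13
Reactants: 22 C11 O-tert-butyldiphenylsilyl ether
Product: 23 C8 ketone
Conditions: Dess–Martin periodinane, NaHCO3, CH2Cl2, rt
Reagents that add atoms: none
Why: Dess–Martin oxidation of the secondary alcohol gives the C8 ketone under neutral conditions.

Step 14
Reactants: 24 (E)-but-2-en-1-ol
Product: 25 (E)-but-2-en-1-yl methyl carbonate
Conditions: ClCO2Me, pyridine, CH2Cl2, 0 °C
Reagents that add atoms: methyl chloroformate, COC(Cl)=O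
Why: O-Acylation gives the allylic carbonate needed as electrophile for the iridium-catalysed allylation.

Step 15
Reactants: 23 C8 ketone; 25 (E)-but-2-en-1-yl methyl carbonate
Product: 27 C30-(but-3-en-2-yl) ketone with R configuration at C32, via trimethylsilyl enol ether 26 (not isolated)
Conditions: LiHMDS, THF, −78 °C, then TMSCl; then [Ir(cod)Cl]2 (2 mol %), (1,1′-binaphthalene-2,2′-diyl) N,N-bis(1-phenylethyl)phosphoramidite (the enantiomer that gives R at C32), CsF, ZnF2, DME, 50 °C
Reagents that add atoms: none
Why: Kinetic enolization goes to C30 because C7 is tertiary and flanked by quaternary C22, and the fluoride-activated silyl enol ether attacks the allyl iridium complex at its substituted terminus (iridium-catalysed branched allylic alkylation), so C32 is set by the ligand while the C30 configuration is of no consequence.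

Step 16
Reactants: 27 C30-(but-3-en-2-yl) ketone
Product: 28 tricyclic ketone with ring C closed (C7–C15 bond, C16–Cl retained)
Conditions: PdCl2(PPh3)2 (10 mol %), Cs2CO3, toluene, 100 °C
Reagents that add atoms: none
Why: Palladium-catalysed intramolecular α-arylation of the ketone, in which zerovalent palladium inserts into C–Br and leaves C–Cl and only the C7 enolate can close a six-membered ring, forms C7–C15 perpendicular to the enolate plane, so ring C is cis-fused to ring F and C7 is fixed with C6 gauche to C23 and C8 anti to C23.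

Step 17
Reactants: 28 tricyclic ketone
Product: 29 tetracyclic ester with cyclopentane A closed (C5–C16 bond)
Conditions: Pd(dba)2 (5 mol %), P(t-Bu)3 (10 mol %), LiHMDS (2.5 equiv), toluene, rt to 50 °C; then NaOMe (cat.), MeOH, rt
Reagents that add atoms: none
Why: Palladium-catalysed intramolecular α-arylation of the ester enolate with the aryl chloride closes the five-membered ring (the C30 ketone enolate cannot reach C16 in the aryl plane), and the benzylic, ester-activated C5 then equilibrates under methoxide to the epimer with CO2Me pseudo-equatorial and trans to C8.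

Step 18
Reactants: 29 tetracyclic ester
Product: 30 phenol (C20–OH) with free C23–OH
Conditions: BCl3 (4 equiv), pentamethylbenzene, CH2Cl2, −78 to −30 °C; MeOH
Reagents that add atoms: none
Why: Lewis-acid debenzylation with a cation scavenger cleaves the aryl and the alkyl benzyl ether at low temperature while the silyl ether, ester, ketone and vinyl group persist.

Step 19
Reactants: 30 phenol
Product: 31 para-quinol dienone (C16–OH, C20 ketone, C14=C15 and C18=C19)
Conditions: PhI(OAc)2, MeCN/H2O (3:1), 0 °C
Reagents that add atoms: water, O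
Why: Oxidative dearomatization of the para-alkylphenol by the trivalent iodine reagent lets water add to C16 on the face of C8, because pyramidalizing C16 in that sense moves C5 and C18 to the side to which C6 is already displaced by the axial C8 (the other face would twist ring A) and the C5 ester lies on the opposite face.

Step 20
Reactants: 31 para-quinol dienone
Product: 32 C23 acetate
Conditions: Ac2O, pyridine, CH2Cl2, 0 °C to rt
Reagents that add atoms: acetic anhydride, CC(=O)OC(C)=O
Why: Acetylation takes the primary C23 hydroxyl and leaves the tertiary C16 hydroxyl.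

Step 21
Reactants: 32 C23 acetate
Product: 33 hydroxy enone (C18–C19 saturated)
Conditions: [(Ph3P)CuH]6 (0.4 equiv), benzene, rt; aq. NH4Cl
Reagents that add atoms: none
Why: Conjugate reduction by the copper hydride hexamer attacks the disubstituted C18=C19 bond of the cross-conjugated dienone and leaves the tetrasubstituted C14=C15 bond, the isolated C8 ketone and the vinyl group.

Step 22
Reactants: 33 hydroxy enone
Product: 34 C11 alcohol
Conditions: HF·pyridine, THF/pyridine, 0 °C to rt
Reagents that add atoms: none
Why: Buffered fluoride cleaves the silyl ether without the basic conditions that would open the β-hydroxy ester by retro-aldol reaction.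

Step 23
Reactants: 34 C11 alcohol
Product: 35 C11 azide
Conditions: PPh3, DIAD, (PhO)2P(O)N3, THF, 0 °C to rt
Reagents that add atoms: diphenylphosphoryl azide, [N-]=[N+]=NP(=O)(Oc1ccccc1)Oc1ccccc1
Why: Mitsunobu azidation converts only the primary C11 hydroxyl, the tertiary C16 hydroxyl being inert.

Step 24
Reactants: 35 C11 azide
Product: 36 C16 O-triethylsilyl ether
Conditions: TESOTf, 2,6-lutidine, CH2Cl2, −78 °C
Reagents that add atoms: triethylsilyl trifluoromethanesulfonate, CC[Si](CC)(CC)OS(=O)(=O)C(F)(F)F
Why: Silylation masks the tertiary C16 hydroxyl, which would otherwise be dehydrated by the reagent of step 27.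

Step 25
Reactants: 36 C16 O-triethylsilyl ether
Product: 37 C34 aldehyde
Conditions: OsO4 (2 mol %), NaIO4, 2,6-lutidine, dioxane/H2O (3:1), rt
Reagents that add atoms: sodium periodate, [Na+].[O-]I(=O)(=O)=O
Why: Lemieux–Johnson cleavage removes the terminal CH2 of the vinyl group and leaves the electron-poor tetrasubstituted enone bond.

Step 26
Reactants: 37 C34 aldehyde
Product: 39 hexacyclic C8 carbinolamine (rings D and G closed), via amino keto aldehyde 38 (not isolated)
Conditions: PMe3, THF/H2O (10:1), 0 °C to rt; concentrate; NaBH(OAc)3, AcOH, ClCH2CH2Cl, 0 °C to rt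
Reagents that add atoms: none
Why: After Staudinger reduction the C11 amine, held 1,3-diaxial to C8 on ring C, adds to the C8 ketone to close ring D as a carbinolamine, its N–H condenses with the C34 aldehyde to a five-membered iminium ion that is reduced (reductive amination, ring G), the bridgehead C8–OH cannot ionize and stays, and only the C30 epimer with the side chain cis to nitrogen closes while the other drains through the ketone enol.

Step 27
Reactants: 39 hexacyclic C8 carbinolamine
Product: 40 hexacyclic C8=C30 enamine (C16 O-triethylsilyl ether)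
Conditions: methyl N-(triethylammoniosulfonyl)carbamate (Burgess reagent), toluene, 25 to 80 °C, argon; filtered through basic alumina and used at once
Reagents that add atoms: none
Why: Proposed new method: the Burgess reagent sulfamoylates the tertiary carbinolamine oxygen and the sulfamate undergoes thermal syn-elimination with the C30 hydrogen, which the cis fusion of rings F and G holds syn-periplanar to the C8–O bond, so the C8=C30 bond forms in one irreversible step without the bridgehead iminium ion and despite the strain of an alkene of the bicyclo[3.3.1]non-1-ene type; the closest known reactions are Burgess dehydrations of tertiary alcohols and of hydroxy lactams to enamides and the making of bridgehead alkenes of this ring size by thermal syn-elimination.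

Step 28
Reactants: 40 hexacyclic C8=C30 enamine
Product: 42 C16 O-triethylsilyl ether of the target, via dioxetane 41 (not isolated)
Conditions: O2, tetraphenylporphyrin (cat.), visible light, CH2Cl2, −78 °C to rt
Reagents that add atoms: dioxygen, O=O
Why: Singlet oxygen from sensitized irradiation adds [2+2] across the electron-rich, twisted C8=C30 bond to give 1,2-dioxetane 41, which cycloreverts on warming into the C8 lactam carbonyl and the C30 ketone. The closest known reaction is the dye-sensitized photooxygenation of enamines and of 2,3-fused indoles to an amide plus a ketone. Ring E is not closed end to end: it arises by fragmentation when the bond shared by rings F and G is cut, so the five- and six-membered rings merge into the nine-membered one while ring D becomes the δ-lactam. No stereocentre is made, and C32, now α to the ketone, keeps its configuration under neutral, cold, aprotic conditions. The step needs dioxetane formation to win over the ene reaction at the C29 and C32 hydrogens and over attack on the enone; the nitrogen lone pair and the strain released at the bridgehead alkene favour the [2+2] path at −78 °C, and the C14=C15 enone bond is too electron-poor to react.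

Step 29
Reactants: 42 C16 O-triethylsilyl ether of the target
Product: 43 CNP0211170.1
Conditions: HF·pyridine, THF, 0 °C
Reagents that add atoms: none
Why: Fluoride cleaves the tertiary silyl ether under non-basic conditions, so the β-hydroxy ester cannot undergo retro-aldol opening and C32 is not epimerized.

**Compound list**

1 | cyclohexane-1,3-dione | O=C1CCCC(=O)C1 | starting material
2 | methyl acrylate | C=CC(=O)OC | starting material
3 | methyl 3-(2,6-dioxocyclohexyl)propanoate | COC(=O)CCC1C(=O)CCCC1=O | intermediate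
4 | methyl 3-(2-iodo-6-oxocyclohex-1-en-1-yl)propanoate | COC(=O)CCC1=C(I)CCCC1=O | intermediate
5 | potassium [(benzyloxy)methyl]trifluoroborate | [K+].F[B-](F)(F)COCc1ccccc1 | starting material
6 | methyl 3-{2-[(benzyloxy)methyl]-6-oxocyclohex-1-en-1-yl}propanoate | COC(=O)CCC1=C(COCc2ccccc2)CCCC1=O | intermediate
7 | methyl 3-{(6S)-2-[(benzyloxy)methyl]-6-hydroxycyclohex-1-en-1-yl}propanoate | COC(=O)CCC1=C(COCc2ccccc2)CCC[C@@H]1O | intermediate
8 | 3-bromo-4-chlorophenol | Oc1ccc(Cl)c(Br)c1 | starting material
9 | benzyl bromide | BrCc1ccccc1 | starting material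
10 | 4-(benzyloxy)-2-bromo-1-chlorobenzene | Clc1ccc(OCc2ccccc2)cc1Br | intermediate
11 | [6-(benzyloxy)-2-bromo-3-chlorophenyl]lithium | [Li]c1c(Br)c(Cl)ccc1OCc1ccccc1 | intermediate
12 | 6-(benzyloxy)-2-bromo-3-chlorobenzaldehyde | O=Cc1c(Br)c(Cl)ccc1OCc1ccccc1 | intermediate
13 | 2,2-dimethyl-1,3-dioxane-4,6-dione (Meldrum's acid) | CC1(C)OC(=O)CC(=O)O1 | starting material
14 | 5-(Ar-methylidene)-2,2-dimethyl-1,3-dioxane-4,6-dione | CC1(C)OC(=O)C(=Cc2c(Br)c(Cl)ccc2OCc2ccccc2)C(=O)O1 | intermediate
15 | 5-(Ar-methyl)-2,2-dimethyl-1,3-dioxane-4,6-dione | CC1(C)OC(=O)C(Cc2c(Br)c(Cl)ccc2OCc2ccccc2)C(=O)O1 | intermediate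
16 | 3-[6-(benzyloxy)-2-bromo-3-chlorophenyl]propanoic acid | OC(=O)CCc1c(Br)c(Cl)ccc1OCc1ccccc1 | intermediate
17 | (1S)-3-[(benzyloxy)methyl]-2-(3-methoxy-3-oxopropyl)cyclohex-2-en-1-yl 3-Ar-propanoate | COC(=O)CCC1=C(COCc2ccccc2)CCC[C@@H]1OC(=O)CCc1c(Br)c(Cl)ccc1OCc1ccccc1 | intermediate
18 | bis(tert-butyldimethylsilyl ketene acetal) of 17, allyl-ester ketene acetal with C13 trans to the ring oxygen | COC(O[Si](C)(C)C(C)(C)C)=CCC1=C(COCc2ccccc2)CCC[C@@H]1O/C(O[Si](C)(C)C(C)(C)C)=C/Cc1c(Br)c(Cl)ccc1OCc1ccccc1 | intermediate
19 | 3-Ar-2-{1-[(benzyloxy)methyl]-2-(3-methoxy-3-oxopropyl)cyclohex-2-en-1-yl}propanoic acid, C22 R and C12 S (CH2OBn anti to the carboxyl carbon C11 in the later ring C) | COC(=O)CCC1=CCCC[C@@]1(COCc2ccccc2)[C@@H](C(=O)O)Cc2c(Br)c(Cl)ccc2OCc2ccccc2 | intermediate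
20 | organoborane from 19 (drawn as monomeric C8–BH2 and C11–O–BH2) | COC(=O)CCC1C([BH2])CCC[C@@]1(COCc2ccccc2)[C@@H](CO[BH2])Cc2c(Br)c(Cl)ccc2OCc2ccccc2 | intermediate
21 | diol: ring-F cyclohexane with C8–OH, C7 chain CH2CH2CO2Me, C22 bearing CH2OBn and CH(CH2OH)CH2Ar (C22, C12 as in 19) | COC(=O)CCC1C(O)CCC[C@@]1(COCc2ccccc2)[C@@H](CO)Cc2c(Br)c(Cl)ccc2OCc2ccccc2 | intermediate
22 | C11 O-tert-butyldiphenylsilyl ether of 21 | COC(=O)CCC1C(O)CCC[C@@]1(COCc2ccccc2)[C@@H](CO[Si](c2ccccc2)(c2ccccc2)C(C)(C)C)Cc2c(Br)c(Cl)ccc2OCc2ccccc2 | intermediate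
23 | C8 ketone from 22 | COC(=O)CCC1C(=O)CCC[C@@]1(COCc2ccccc2)[C@@H](CO[Si](c2ccccc2)(c2ccccc2)C(C)(C)C)Cc2c(Br)c(Cl)ccc2OCc2ccccc2 | intermediate
24 | (E)-but-2-en-1-ol | C/C=C/CO | starting material
25 | (E)-but-2-en-1-yl methyl carbonate | C/C=C/COC(=O)OC | intermediate
26 | C8 O-trimethylsilyl enol ether of 23 (C8=C30) | COC(=O)CCC1C(O[Si](C)(C)C)=CCC[C@@]1(COCc2ccccc2)[C@@H](CO[Si](c2ccccc2)(c2ccccc2)C(C)(C)C)Cc2c(Br)c(Cl)ccc2OCc2ccccc2 | intermediate
27 | ketone 23 carrying (2R)-but-3-en-2-yl on C30 | COC(=O)CCC1C(=O)C([C@H](C)C=C)CC[C@@]1(COCc2ccccc2)[C@@H](CO[Si](c2ccccc2)(c2ccccc2)C(C)(C)C)Cc2c(Br)c(Cl)ccc2OCc2ccccc2 | intermediate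
28 | tricyclic ketone: ring C closed by C7–C15, rings C and F cis-fused, C11 (on C12) cis to C8, C16–Cl and C20–OBn on the arene | COC(=O)CC[C@@]12C(=O)C([C@H](C)C=C)CC[C@@]2(COCc3ccccc3)[C@@H](CO[Si](c3ccccc3)(c3ccccc3)C(C)(C)C)Cc3c(OCc4ccccc4)ccc(Cl)c31 | intermediate
29 | tetracyclic ester: cyclopentane A closed by C5–C16, CO2Me on C5 trans to C8 | COC(=O)[C@@H]1C[C@@]23C(=O)C([C@H](C)C=C)CC[C@@]3(COCc5ccccc5)[C@@H](CO[Si](c5ccccc5)(c5ccccc5)C(C)(C)C)Cc4c(OCc5ccccc5)ccc1c42 | intermediate
30 | phenol (C20–OH) with C23–OH, from 29 | COC(=O)[C@@H]1C[C@@]23C(=O)C([C@H](C)C=C)CC[C@@]3(CO)[C@@H](CO[Si](c5ccccc5)(c5ccccc5)C(C)(C)C)Cc4c(O)ccc1c42 | intermediate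
31 | para-quinol dienone: C16–OH cis to C8 and trans to CO2Me, C20 ketone, C14=C15 and C18=C19 | COC(=O)[C@@H]1C[C@@]23C(=O)C([C@H](C)C=C)CC[C@@]3(CO)[C@@H](CO[Si](c5ccccc5)(c5ccccc5)C(C)(C)C)CC4=C2[C@]1(O)C=CC4=O | intermediate
32 | C23 acetate of 31 | COC(=O)[C@@H]1C[C@@]23C(=O)C([C@H](C)C=C)CC[C@@]3(COC(C)=O)[C@@H](CO[Si](c5ccccc5)(c5ccccc5)C(C)(C)C)CC4=C2[C@]1(O)C=CC4=O | intermediate
33 | hydroxy enone (C18–C19 saturated) | COC(=O)[C@@H]1C[C@@]23C(=O)C([C@H](C)C=C)CC[C@@]3(COC(C)=O)[C@@H](CO[Si](c5ccccc5)(c5ccccc5)C(C)(C)C)CC4=C2[C@]1(O)CCC4=O | intermediate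
34 | C11 alcohol from 33 | COC(=O)[C@@H]1C[C@@]23C(=O)C([C@H](C)C=C)CC[C@@]3(COC(C)=O)[C@@H](CO)CC4=C2[C@]1(O)CCC4=O | intermediate
35 | C11 azide | COC(=O)[C@@H]1C[C@@]23C(=O)C([C@H](C)C=C)CC[C@@]3(COC(C)=O)[C@@H](CN=[N+]=[N-])CC4=C2[C@]1(O)CCC4=O | intermediate
36 | C16 O-triethylsilyl ether of 35 | COC(=O)[C@@H]1C[C@@]23C(=O)C([C@H](C)C=C)CC[C@@]3(COC(C)=O)[C@@H](CN=[N+]=[N-])CC4=C2[C@]1(O[Si](CC)(CC)CC)CCC4=O | intermediate
37 | C34 aldehyde (side chain CH(CH3)CHO on C30) | COC(=O)[C@@H]1C[C@@]23C(=O)C([C@H](C)C=O)CC[C@@]3(COC(C)=O)[C@@H](CN=[N+]=[N-])CC4=C2[C@]1(O[Si](CC)(CC)CC)CCC4=O | intermediate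
38 | C11 amine of 37 | COC(=O)[C@@H]1C[C@@]23C(=O)C([C@H](C)C=O)CC[C@@]3(COC(C)=O)[C@@H](CN)CC4=C2[C@]1(O[Si](CC)(CC)CC)CCC4=O | intermediate
39 | hexacyclic carbinolamine: N10 bonded to C8, C11 and C34; C8–OH; rings F and G cis-fused | COC(=O)[C@@H]1C[C@@]23[C@@]6(O)N4C[C@@H](CC5=C2[C@]1(O[Si](CC)(CC)CC)CCC5=O)[C@]3(COC(C)=O)CC[C@@H]6[C@H](C)C4 | intermediate
40 | hexacyclic C8=C30 enamine, C16 O-triethylsilyl ether (key-step precursor) | COC(=O)[C@@H]1C[C@@]23C=6N4C[C@@H](CC5=C2[C@]1(O[Si](CC)(CC)CC)CCC5=O)[C@]3(COC(C)=O)CCC6[C@H](C)C4 | intermediate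
41 | 1,2-dioxetane across C8–C30 | COC(=O)[C@@H]1C[C@@]23C6(OO7)N4C[C@@H](CC5=C2[C@]1(O[Si](CC)(CC)CC)CCC5=O)[C@]3(COC(C)=O)CCC67[C@H](C)C4 | intermediate
42 | C16 O-triethylsilyl ether of CNP0211170.1 (key-step product) | COC(=O)[C@@H]1C[C@@]23C(=O)N4C[C@@H](CC5=C2[C@]1(O[Si](CC)(CC)CC)CCC5=O)[C@]3(COC(C)=O)CCC(=O)[C@H](C)C4 | intermediate
43 | CNP0211170.1 | COC(=O)[C@@H]1C[C@@]23C(=O)N4C[C@@H](CC5=C2[C@]1(O)CCC5=O)[C@]3(COC(C)=O)CCC(=O)[C@H](C)C4 | target

**Step count**

Total: 29 steps. Longest linear sequence: 24 steps (steps 1–4, 9–13, 15–29; the arene branch, steps 5–8, is equally long).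

**Steps most likely to fail**

1. Step 27 (bridgehead enamine). The O-sulfamate may not eliminate because the alkene it must form is strained, or the ring-opened amino ketone tautomer may be sulfamoylated on nitrogen instead. Fallback by known chemistry that needs no enamine: it sets out from carbinolamine 39 and comes back at 42. PhI(OAc)2, I2 and visible light under O2 in CH2Cl2 turn the C8–OH into its hypoiodite; the alkoxy radical cuts the C8–C30 bond so that the lactam carbonyl forms, and the C30 radical takes up O2 to give the nine-membered C30-hydroperoxy lactam F1. Ac2O and pyridine then dehydrate the secondary hydroperoxide to ketone 42. This is the alkoxy-radical fragmentation used to expand bicyclic hemiaminals and lactols to medium rings.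

2. Step 28 (key step). The ene reaction at the C29 or C32 hydrogens may compete with dioxetane formation, or the strained enamine may be hydrolysed back to 39 by traces of water. Fallback: from 40 back to 42 by ozonolysis (O3, 1 equiv, CH2Cl2, −78 °C, then Me2S). Ozone adds to the same electron-rich bond by [3+2] cycloaddition, cannot take the ene path, and the Criegee cleavage of an enamine gives the amide and the ketone directly; no new compound is isolated (F0).

3. Step 10 (Ireland–Claisen). Chair and boat transition states or incomplete control of ketene acetal geometry may erode the C12 configuration, and the rearrangement onto the tetrasubstituted alkene may be slow. Fallback that sets C12 by an auxiliary: it sets out from 7 and 12 and comes back at 19.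
   - Acetylation of 7 (Ac2O, pyridine) gives the allylic acetate F2.
   - Ireland–Claisen rearrangement (LDA, TBSCl, THF, −78 to 65 °C) gives the C22 acetic acid F3; C22 is set by chirality transfer alone and no C12 issue arises.
   - Pivaloyl chloride and Et3N, then lithiated (S)-4-benzyloxazolidin-2-one, give the N-acyl oxazolidinone F4.
   - Aldehyde 12 is reduced (NaBH4, MeOH) to the benzylic alcohol F5 and brominated (PBr3, Et2O) to the benzylic bromide F6.
   - NaHMDS, then F6, alkylates the Z enolate of F4 on the face away from the benzyl group to give the alkylated imide F7 with the required C12 configuration.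
   - LiOH and H2O2 in THF/H2O at 0 °C remove the auxiliary and return acid 19.

**Further compounds**

F1 | step 27 | C30-hydroperoxy nine-membered lactam (C16 O-triethylsilyl ether) | COC(=O)[C@@H]1C[C@@]23C(=O)N4C[C@@H](CC5=C2[C@]1(O[Si](CC)(CC)CC)CCC5=O)[C@]3(COC(C)=O)CCC(OO)[C@H](C)C4
F0 | step 28 | none | none
F2 | step 10 | (1S)-3-[(benzyloxy)methyl]-2-(3-methoxy-3-oxopropyl)cyclohex-2-en-1-yl acetate | COC(=O)CCC1=C(COCc2ccccc2)CCC[C@@H]1OC(C)=O
F3 | step 10 | 2-{1-[(benzyloxy)methyl]-2-(3-methoxy-3-oxopropyl)cyclohex-2-en-1-yl}acetic acid (C22 as in 19) | COC(=O)CCC1=CCCC[C@@]1(COCc2ccccc2)CC(=O)O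
F4 | step 10 | N-acyl (S)-4-benzyloxazolidin-2-one of F3 | COC(=O)CCC1=CCCC[C@@]1(COCc2ccccc2)CC(=O)N1[C@@H](Cc2ccccc2)COC1=O
F5 | step 10 | [6-(benzyloxy)-2-bromo-3-chlorophenyl]methanol | OCc1c(Br)c(Cl)ccc1OCc1ccccc1
F6 | step 10 | 1-(benzyloxy)-3-bromo-2-(bromomethyl)-4-chlorobenzene | BrCc1c(Br)c(Cl)ccc1OCc1ccccc1
F7 | step 10 | C12-alkylated N-acyl oxazolidinone (C12 as in 19) | COC(=O)CCC1=CCCC[C@@]1(COCc2ccccc2)[C@H](Cc2c(Br)c(Cl)ccc2OCc2ccccc2)C(=O)N1[C@@H](Cc2ccccc2)COC1=O
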